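The oxolane ring (O1, C2–C5) with its cis-related stereocentres C2 and C5 is cut at O1–C2 and C4–C5. This maps C2–C3–C4 onto a donor–acceptor cyclopropane and C5–O1 onto pentanal. One magnesium-catalysed dynamic kinetic asymmetric (3+2) annulation closes the ring, forms both bonds and sets both stereocentres. The precursor is a racemic cyclopropane-1,1-diester whose (E)-hexadec-1-enyl donor activates the ring and later becomes the CH2C(=O)C14H29 arm by a regioselective Wacker oxidation. The two esters on C4 are spectators and are removed by decarboxylation. Locants here are those of the target (C2 bears the ketone arm, C5 the butyl group).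

Key step: step 2

Remark 1: the sense of induction of the magnesium–pybox catalyst is assumed such that the (S,S) ligand, 2,6-bis[(4S)-4-tert-butyl-4,5-dihydro-1,3-oxazol-2-yl]pyridine, selects (S)-3 and leads to (2R,5R)-5. If a small-scale test shows the opposite sense, the equally available (R,R) ligand takes its place without other change.

Remark 2: 6, 7 and 8 are carried as mixtures of epimers at C3, a centre that loses its substituent in step 5.

Step 1
Reactants: 1 dimethyl 2-ethenylcyclopropane-1,1-dicarboxylate (racemic); 2 hexadec-1-ene
Product: 3 dimethyl 2-[(E)-hexadec-1-en-1-yl]cyclopropane-1,1-dicarboxylate (racemic)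
Conditions: second-generation Grubbs catalyst RuCl2(=CHPh)(H2IMes)(PCy3) (3 mol %), 2 (3 equiv), CH2Cl2, 40 °C
Reagents that add atoms: none
Why: Olefin cross-metathesis between the terminal alkene 2 and the vinyl group of 1 expels ethene and should equilibrate towards the (E)-1,2-disubstituted alkene, while the cyclopropane and its esters are inert to the ruthenium carbene; no stereocentre is created and 3 stays racemic.

Step 2
Reactants: 3 dimethyl 2-[(E)-hexadec-1-en-1-yl]cyclopropane-1,1-dicarboxylate (racemic); 4 pentanal
Product: 5 dimethyl (2R,5R)-2-butyl-5-[(E)-hexadec-1-en-1-yl]oxolane-3,3-dicarboxylate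
Conditions: MgI2 (10 mol %), (S,S)-t-Bu-pybox (12 mol %), 4 (3 equiv), CCl4, rt
Reagents that add atoms: none
Why: The magnesium–pybox complex chelates both ester carbonyls and weakens the C1–C2 bond of 3, so that reversible opening to an (E)-allyl cation/magnesium malonate pair interconverts the cyclopropane enantiomers, while the oxygen of 4 attacks the matched enantiomer at the allylic donor carbon in an SN2-like manner with inversion and the resulting oxocarbenium/malonate pair collapses by C–C bond formation. The closest known reaction type is the Lewis-acid-catalysed (3+2) annulation of aldehydes with donor–acceptor cyclopropane diesters in its dynamic kinetic asymmetric MgI2–pybox form, established for styryl and electron-rich aryl donors. The oxolane closes by attack of the malonate carbon on the oxocarbenium carbon, formally a 5-endo-trig (aldol-type) closure onto a cation through an envelope transition state. The alkenyl-bearing centre (C5 of 5, R) is set under catalyst control by inversion of the selected cyclopropane enantiomer, and the butyl-bearing centre (C2 of 5, R) is set relative to it by the envelope in which both substituents lie pseudoequatorial, which gives the 2,5-cis ring. The step needs racemisation of 3 to outpace reaction of the mismatched enantiomer, attack at the ring-side allyl terminus, and O- and not C-reactivity of the aldehyde; the secondary–secondary allyl cation available from the (E)-alkenyl donor, the release of ring strain coupled to five-membered closure, and the mild Lewis acid should secure these. In the locants of 5 the new bonds are O1–C5 and C2–C3, which are O1–C2 and C4–C5 of the target.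

Step 3
Reactants: 5 dimethyl (2R,5R)-2-butyl-5-[(E)-hexadec-1-en-1-yl]oxolane-3,3-dicarboxylate
Product: 6 methyl (2R,5R)-2-butyl-5-[(E)-hexadec-1-en-1-yl]oxolane-3-carboxylate (C3 epimers)
Conditions: LiCl (3 equiv), H2O (2 equiv), DMSO, 150 °C
Reagents that add atoms: none
Why: Krapcho dealkoxycarbonylation: chloride demethylates one ester by SN2 attack on its methyl group, the resulting carboxylate loses CO2 and the ester enolate is protonated by water, which leaves C2 and C5 untouched and makes C3 an inconsequential epimer mixture.

Step 4
Reactants: 6 methyl (2R,5R)-2-butyl-5-[(E)-hexadec-1-en-1-yl]oxolane-3-carboxylate (C3 epimers)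
Product: 7 (2R,5R)-2-butyl-5-[(E)-hexadec-1-en-1-yl]oxolane-3-carboxylic acid (C3 epimers)
Conditions: LiOH·H2O (5 equiv), THF/MeOH/H2O, 50 °C; then 1 M HCl
Reagents that add atoms: lithium hydroxide, [Li+].[OH-] (its oxygen becomes the carboxyl OH)
Why: Saponification by acyl–oxygen cleavage of the remaining methyl ester, under conditions that affect neither the allylic ether nor the alkene; epimerisation at C3 is of no consequence.

Step 5
Reactants: 7 (2R,5R)-2-butyl-5-[(E)-hexadec-1-en-1-yl]oxolane-3-carboxylic acid (C3 epimers)
Product: 9 (2R,5R)-2-butyl-5-[(E)-hexadec-1-en-1-yl]oxolane, via Barton ester 8 (not isolated)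
Conditions: N-hydroxypyridine-2-thione, DCC, DMAP (cat.), CH2Cl2, 0 °C to rt, dark; then t-BuSH, hν (tungsten lamp), rt
Reagents that add atoms: N-hydroxypyridine-2-thione, ON1C=CC=CC1=S (its atoms stand only in intermediate 8; none remains in 9)
Why: Barton reductive decarboxylation: the O-acyl thiohydroxamate 8 fragments in a thiyl-radical chain to CO2 and the secondary C3 radical, which takes hydrogen from t-BuSH and has no favourable cyclisation or β-scission path (attack on the alkene would be 4-exo or 5-endo), so C2 and C5 are retained and any thiyl-induced E/Z drift of the alkene is erased in step 6.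

Step 6
Reactants: 9 (2R,5R)-2-butyl-5-[(E)-hexadec-1-en-1-yl]oxolane
Product: 10 1-[(2R,5R)-5-butyloxolan-2-yl]hexadecan-2-one
Conditions: Pd(OAc)2 (5 mol %), 1,4-benzoquinone (1.1 equiv), aq HBF4, DMA/MeCN/H2O, rt
Reagents that add atoms: water, O
Why: Wacker-type oxidation of an internal alkene by divalent palladium with benzoquinone as terminal oxidant: the inductively withdrawing allylic ring oxygen should direct hydroxypalladation so that water is delivered to the remote alkene carbon, giving the β-alkoxy ketone, and the base-free medium at room temperature should not trigger retro-oxa-Michael epimerisation of the adjacent ring centre.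

Compound list
1 | dimethyl 2-ethenylcyclopropane-1,1-dicarboxylate (racemic) | C=CC1CC1(C(=O)OC)C(=O)OC | starting material
2 | hexadec-1-ene | C=CCCCCCCCCCCCCCC | starting material
3 | dimethyl 2-[(E)-hexadec-1-en-1-yl]cyclopropane-1,1-dicarboxylate (racemic) | CCCCCCCCCCCCCC/C=C/C1CC1(C(=O)OC)C(=O)OC | intermediate
4 | pentanal | CCCCC=O | starting material
5 | dimethyl (2R,5R)-2-butyl-5-[(E)-hexadec-1-en-1-yl]oxolane-3,3-dicarboxylate | CCCCCCCCCCCCCC/C=C/[C@H]1CC(C(=O)OC)(C(=O)OC)[C@@H](CCCC)O1 | intermediate
6 | methyl (2R,5R)-2-butyl-5-[(E)-hexadec-1-en-1-yl]oxolane-3-carboxylate (C3 epimers) | CCCCCCCCCCCCCC/C=C/[C@H]1CC(C(=O)OC)[C@@H](CCCC)O1 | intermediate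
7 | (2R,5R)-2-butyl-5-[(E)-hexadec-1-en-1-yl]oxolane-3-carboxylic acid (C3 epimers) | CCCCCCCCCCCCCC/C=C/[C@H]1CC(C(=O)O)[C@@H](CCCC)O1 | intermediate
8 | Barton ester, 2-thioxopyridin-1(2H)-yl (2R,5R)-2-butyl-5-[(E)-hexadec-1-en-1-yl]oxolane-3-carboxylate (C3 epimers; formed and consumed in the flask) | CCCCCCCCCCCCCC/C=C/[C@H]1CC(C(=O)ON2C=CC=CC2=S)[C@@H](CCCC)O1 | intermediate
9 | (2R,5R)-2-butyl-5-[(E)-hexadec-1-en-1-yl]oxolane | CCCCCCCCCCCCCC/C=C/[C@H]1CC[C@@H](CCCC)O1 | intermediate
10 | 1-[(2R,5R)-5-butyloxolan-2-yl]hexadecan-2-one | CCCCCCCCCCCCCCC(=O)C[C@H]1CC[C@@H](CCCC)O1 | target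

Total step count: 6. Longest linear sequence: 6 steps (1 → 3 → 5 → 6 → 7 → 9 → 10).

Steps most likely to fail

First, step 2. Opening of the cyclopropane to the allyl cation/malonate pair may be too slow with a purely alkyl-substituted alkenyl donor. The enantiomers of 3 would then not equilibrate, and the annulation would run as a plain kinetic resolution that stalls near half conversion with falling enantiomeric purity. Self-aldol condensation of 4 under the Lewis acid may add to this. The fallback builds the oxolane by catalyst-controlled O-allylation instead of annulation. It sets out from 2, which is needed only at its end, and from purchased (R)-2-butyloxirane. Copper-catalysed opening of the epoxide at its terminal carbon with CH2=CHCH2MgBr (CuI cat., THF, −30 °C) should give (5R)-non-1-en-5-ol F1. Cross-metathesis with (Z)-but-2-ene-1,4-diyl diacetate (second-generation Grubbs catalyst RuCl2(=CHPh)(H2IMes)(PCy3), CH2Cl2, 40 °C) should give (2E,6R)-6-hydroxydec-2-en-1-yl acetate F2. Intramolecular Tsuji–Trost etherification with zerovalent palladium (Pd2(dba)3·CHCl3, the antipode of the DACH-phenyl Trost ligand that is matched to the cis ring, Et3N, CH2Cl2, rt) should close (2R,5R)-2-butyl-5-ethenyloxolane F3. Its carbinol centre comes from the epoxide and its new centre from the ligand. Cross-metathesis of F3 with 2 under the conditions of step 1 comes back to the route at 9, so that steps 1 to 5 are bypassed.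

Second, step 6. Hydroxypalladation may be insufficiently regioselective, with attack at the alkene carbon next to the ring. A palladium hydride may move the alkene along the chain before oxidation. The acid may also open the allylic ether or epimerise the β-alkoxy ketone by retro-oxa-Michael reaction. The fallback fixes the position of the carbonyl by acyl-anion alkylation and sets out from 9. Ozonolysis with reductive work-up (O3, CH2Cl2/MeOH, −78 °C; then NaBH4) should give [(2R,5R)-5-butyloxolan-2-yl]methanol F4 without exposing an epimerisable aldehyde. Iodination (I2, PPh3, imidazole, CH2Cl2, 0 °C) should give (2R,5R)-2-butyl-5-(iodomethyl)oxolane F5. Pentadecanal and propane-1,3-dithiol (BF3·OEt2, CH2Cl2) give 2-tetradecyl-1,3-dithiane F6, which is lithiated (n-BuLi, THF, −30 °C) and alkylated with F5 (DMPU, −30 °C to rt). This Corey–Seebach alkylation should give 2-{[(2R,5R)-5-butyloxolan-2-yl]methyl}-2-tetradecyl-1,3-dithiane F7. Buffered dithiane hydrolysis (MeI, CaCO3, MeCN/H2O, 45 °C) comes back to the route at 10.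

Third, step 3. At 150 °C the ester enolate formed after loss of CO2 may expel the ring oxygen in an E1cB opening, which would scramble or destroy the butyl-bearing centre. The hindered diester may also resist dealkylation by chloride, so that conversion stays incomplete. The fallback sets out from 5 and avoids the ester enolate. Double saponification (KOH, EtOH/H2O, reflux; then 1 M HCl) should give (2R,5R)-2-butyl-5-[(E)-hexadec-1-en-1-yl]oxolane-3,3-dicarboxylic acid F8. Thermal decarboxylation of this malonic acid (pyridine, 100 °C) passes through a cyclic transition state and an enediol and comes back to the route at 7, so that 6 is bypassed.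

Further compounds
F1 | step 2 | (5R)-non-1-en-5-ol | CCCC[C@@H](O)CCC=C
F2 | step 2 | (2E,6R)-6-hydroxydec-2-en-1-yl acetate | CCCC[C@@H](O)CC/C=C/COC(C)=O
F3 | step 2 | (2R,5R)-2-butyl-5-ethenyloxolane | C=C[C@H]1CC[C@@H](CCCC)O1
F4 | step 6 | [(2R,5R)-5-butyloxolan-2-yl]methanol | OC[C@H]1CC[C@@H](CCCC)O1
F5 | step 6 | (2R,5R)-2-butyl-5-(iodomethyl)oxolane | IC[C@H]1CC[C@@H](CCCC)O1
F6 | step 6 | 2-tetradecyl-1,3-dithiane | CCCCCCCCCCCCCCC1SCCCS1
F7 | step 6 | 2-{[(2R,5R)-5-butyloxolan-2-yl]methyl}-2-tetradecyl-1,3-dithiane | CCCCCCCCCCCCCCC1(C[C@H]2CC[C@@H](CCCC)O2)SCCCS1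
F8 | step 3 | (2R,5R)-2-butyl-5-[(E)-hexadec-1-en-1-yl]oxolane-3,3-dicarboxylic acid | CCCCCCCCCCCCCC/C=C/[C@H]1CC(C(=O)O)(C(=O)O)[C@@H](CCCC)O1
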